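**Retrosynthetic overview**
1. Gentiside H is (S)-18-methylicosyl 2,3-dihydroxybenzoate; the last disconnection is at the two phenolic O–benzyl bonds of bis-benzyl ether 13 (hydrogenolysis).
2. The key disconnection is C10–C11 of the icosyl chain (numbered from the ester oxygen). It is made by a nickel-electrocatalytic doubly decarboxylative C(sp3)–C(sp3) coupling of two N-acyloxyphthalimides: 6 (C11–C20 half) and 12 (C1–C10 half, already carrying the protected aryl ester).
3. Enabling feature: C10 and C11 are plain CH2 groups inside the unbranched (CH2)17 run. C10 is nine CH2 from the ester oxygen and the benzene ring, and C11 is seven CH2 from the C18 stereocentre, so each is the radical carbon of a simple ω-substituted undecanoic acid with nothing nearby to cyclise, eliminate or epimerise.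
4. Acid 5 comes from (S)-1-bromo-2-methylbutane (C18 bought from the chiral pool) and 7-bromoheptanoic acid by copper-catalysed Grignard alkylation. Acid 11 comes from 2,3-dihydroxybenzoic acid by carboxylate alkylation with tert-butyl 11-bromoundecanoate, benzylation and tert-butyl ester cleavage.
5. No ring is formed in the route: the only ring, the benzene ring, is bought with 2,3-dihydroxybenzoic acid.

Key step: step 7

Remark: compounds 1, 2, 7 and 8 are taken as catalogue compounds; the configuration at C18 is read from the SMILES as (S), the same sense as in (S)-1-bromo-2-methylbutane.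

**Route**

Step 1
Reactants: 1 (S)-1-bromo-2-methylbutane; 2 7-bromoheptanoic acid
Product: 5 (S)-9-methylundecanoic acid, via (S)-2-methylbutylmagnesium bromide 3 (not isolated), via chloromagnesium 7-bromoheptanoate 4 (not isolated)
Conditions: 1 (1.3 equiv), Mg, THF, reflux; separately 2, MeMgCl (1.0 equiv), THF, −20 °C; then Grignard solution added, Li2CuCl4 (3 mol%), THF, −20 °C to rt; aq. HCl
Reagents that add atoms: none
Why: Kochi-type copper-catalysed cross-coupling of a primary alkyl Grignard reagent with a primary alkyl bromide, run on the magnesium carboxylate so that the acid function is inert; the C–Mg bond is on the CH2 next to the stereocentre, so the (S) centre bought with 1 should not be touched.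

Step 2
Reactants: 5 (S)-9-methylundecanoic acid
Product: 6 1,3-dioxoisoindolin-2-yl (S)-9-methylundecanoate
Conditions: N-hydroxyphthalimide (1.1 equiv), DIC (1.1 equiv), DMAP (5 mol%), CH2Cl2, rt
Reagents that add atoms: N-hydroxyphthalimide, O=C1c2ccccc2C(=O)N1O
Why: Carbodiimide (Steglich-type) esterification of an unhindered primary acid with the acidic N–OH group should give the redox-active ester cleanly, and no stereocentre is near the reacting carbonyl.

Step 3
Reactants: 7 2,3-dihydroxybenzoic acid; 8 tert-butyl 11-bromoundecanoate
Product: 9 tert-butyl 11-[(2,3-dihydroxybenzoyl)oxy]undecanoate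
Conditions: 7 (1.2 equiv), KHCO3 (1.3 equiv), NaI (10 mol%), DMF, 60 °C
Reagents that add atoms: none
Why: SN2 O-alkylation of the carboxylate; bicarbonate deprotonates only the carboxylic acid (pKa about 3) and not the phenols (pKa about 10), so the ester should form chemoselectively.

Step 4
Reactants: 9 tert-butyl 11-[(2,3-dihydroxybenzoyl)oxy]undecanoate
Product: 10 tert-butyl 11-{[2,3-bis(benzyloxy)benzoyl]oxy}undecanoate
Conditions: BnBr (2.5 equiv), K2CO3 (3 equiv), DMF, 60 °C
Reagents that add atoms: benzyl bromide, BrCc1ccccc1
Why: Williamson ether synthesis; carbonate in DMF deprotonates both phenols (including the hydrogen-bonded 2-OH), and both esters are inert to a non-nucleophilic base.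

Step 5
Reactants: 10 tert-butyl 11-{[2,3-bis(benzyloxy)benzoyl]oxy}undecanoate
Product: 11 11-{[2,3-bis(benzyloxy)benzoyl]oxy}undecanoic acid
Conditions: TFA/CH2Cl2 (1:4), 0 °C to rt
Reagents that add atoms: none
Why: Acidolysis of the tert-butyl ester by loss of the tert-butyl cation; the primary alkyl benzoate and the aryl benzyl ethers should survive a short exposure to TFA at room temperature.

Step 6
Reactants: 11 11-{[2,3-bis(benzyloxy)benzoyl]oxy}undecanoic acid
Product: 12 11-[(1,3-dioxoisoindolin-2-yl)oxy]-11-oxoundecyl 2,3-bis(benzyloxy)benzoate
Conditions: N-hydroxyphthalimide (1.1 equiv), DIC (1.1 equiv), DMAP (5 mol%), CH2Cl2, rt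
Reagents that add atoms: N-hydroxyphthalimide, O=C1c2ccccc2C(=O)N1O
Why: Carbodiimide (Steglich-type) esterification as in step 2; with the phenols capped, the carboxylic acid is the only acylating site and the benzoate and benzyl ethers are spectators.

Step 7
Reactants: 6 1,3-dioxoisoindolin-2-yl (S)-9-methylundecanoate; 12 11-[(1,3-dioxoisoindolin-2-yl)oxy]-11-oxoundecyl 2,3-bis(benzyloxy)benzoate
Product: 13 (S)-18-methylicosyl 2,3-bis(benzyloxy)benzoate
Conditions: 12 (1 equiv), 6 (3 equiv), NiCl2·6H2O (20 mol%), 2,2':6',2''-terpyridine (20 mol%), AgNO3 (0.3 equiv), NMP, (+)Mg/(−)RVC, undivided cell, constant current (ca. 2.5 F/mol), rt; aq. HCl work-up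
Reagents that add atoms: none
Why: Both N-acyloxyphthalimides are reduced at the silver-nanoparticle-coated cathode or by low-valent terpyridine–nickel, the radical anions lose phthalimide anion and CO2, and the two primary alkyl radicals (C10 of the aryl half, C11 of the branched half) are collected on nickel as a dialkyl-Ni(III) species that reductively eliminates the C10–C11 σ-bond, with the magnesium anode as terminal reductant. The closest known reaction type is the nickel-electrocatalytic doubly decarboxylative C(sp3)–C(sp3) cross-coupling of two redox-active esters, a reductive, catalysed counterpart of the mixed Kolbe electrolysis that is established for primary–primary pairs. No ring is closed and no stereocentre is formed; the C18 centre sits seven methylenes from the radical carbon and is never part of a radical, an organonickel or an enolisable position, so its (S) configuration should be carried through unchanged. The selectivity needed is cross- over homo-coupling, which is statistical and is secured for the limiting partner 12 by the threefold excess of 6, whose homodimer is a hydrocarbon that should separate from the aryl ester on silica. Chemoselectivity rests on the reductive regime: the electron-rich 2,3-dialkoxybenzoate that an anodic Kolbe coupling would oxidise, the benzyl ethers and the benzoate ester all lie well beyond the potential at which the N–O bond is cleaved, and the ten methylenes between radical and arene rule out cyclisation.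

Step 8
Reactants: 13 (S)-18-methylicosyl 2,3-bis(benzyloxy)benzoate
Product: 14 Gentiside H, (S)-18-methylicosyl 2,3-dihydroxybenzoate
Conditions: H2 (1 atm), 10% Pd/C, EtOAc/EtOH, rt
Reagents that add atoms: none
Why: Palladium-catalysed hydrogenolysis of the two aryl benzyl ethers; the alkyl benzoate has no benzylic C–O bond, and the saturated chain and the remote stereocentre are inert.

**Compound list**
1 | (S)-1-bromo-2-methylbutane | CC[C@H](C)CBr | starting material
2 | 7-bromoheptanoic acid | OC(=O)CCCCCCBr | starting material
3 | (S)-2-methylbutylmagnesium bromide | CC[C@H](C)C[Mg]Br | intermediate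
4 | chloromagnesium 7-bromoheptanoate | BrCCCCCCC(=O)O[Mg]Cl | intermediate
5 | (S)-9-methylundecanoic acid | CC[C@H](C)CCCCCCCC(=O)O | intermediate
6 | 1,3-dioxoisoindolin-2-yl (S)-9-methylundecanoate | CC[C@H](C)CCCCCCCC(=O)ON1C(=O)c2ccccc2C1=O | intermediate
7 | 2,3-dihydroxybenzoic acid | OC(=O)c1cccc(O)c1O | starting material
8 | tert-butyl 11-bromoundecanoate | CC(C)(C)OC(=O)CCCCCCCCCCBr | starting material
9 | tert-butyl 11-[(2,3-dihydroxybenzoyl)oxy]undecanoate | CC(C)(C)OC(=O)CCCCCCCCCCOC(=O)c1cccc(O)c1O | intermediate
10 | tert-butyl 11-{[2,3-bis(benzyloxy)benzoyl]oxy}undecanoate | CC(C)(C)OC(=O)CCCCCCCCCCOC(=O)c1cccc(OCc2ccccc2)c1OCc1ccccc1 | intermediate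
11 | 11-{[2,3-bis(benzyloxy)benzoyl]oxy}undecanoic acid | OC(=O)CCCCCCCCCCOC(=O)c1cccc(OCc2ccccc2)c1OCc1ccccc1 | intermediate
12 | 11-[(1,3-dioxoisoindolin-2-yl)oxy]-11-oxoundecyl 2,3-bis(benzyloxy)benzoate | O=C(CCCCCCCCCCOC(=O)c1cccc(OCc2ccccc2)c1OCc1ccccc1)ON1C(=O)c2ccccc2C1=O | intermediate
13 | (S)-18-methylicosyl 2,3-bis(benzyloxy)benzoate | CC[C@H](C)CCCCCCCCCCCCCCCCCOC(=O)c1cccc(OCc2ccccc2)c1OCc1ccccc1 | intermediate
14 | Gentiside H, (S)-18-methylicosyl 2,3-dihydroxybenzoate | CC[C@H](C)CCCCCCCCCCCCCCCCCOC(=O)c1cccc(O)c1O | target

**Summary**
Total step count: 8.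
Longest linear sequence: 6 steps (steps 3, 4, 5, 6, 7, 8, from 7 and 8); the other branch is steps 1, 2, 7, 8.

**Steps most likely to fail**

Step 7. The risk is that statistical homo-coupling consumes the limiting redox-active ester, or that the esters are reduced to the alkane or hydrolysed before the radicals are captured on nickel. The fallback forms the same C10–C11 bond by polar copper-catalysed chemistry, sets out from 1 (through its Grignard reagent 3) and from 7, and comes back to the route at 14. Grignard reagent 3 would be coupled (Li2CuCl4 cat., THF, −20 °C) with an excess of 1,6-dibromohexane (BrCCCCCCBr, 3 equiv) to give (S)-1-bromo-8-methyldecane F1. With magnesium in THF this would give (S)-8-methyldecylmagnesium bromide F2, which would be coupled in the same way with an excess of 1,10-dibromodecane (BrCCCCCCCCCCBr, 3 equiv) to give (S)-1-bromo-18-methylicosane F3. Bromide F3 would then alkylate the carboxylate of 7 (KHCO3, NaI, DMF, 70 °C, as in step 3) to give 14 directly, without phenol protection.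

Step 1. The risk is Wurtz-type homo-coupling or β-hydride loss of the β-branched Grignard reagent, and incomplete conversion because the magnesium carboxylate is poorly soluble. The fallback replaces the organometallic alkylation by olefination and reduction, sets out from 1 and comes back at 5. Bromide 1 would be heated with triphenylphosphine (MeCN, reflux) to give (S)-(2-methylbutyl)triphenylphosphonium bromide F4. Deprotonation (NaHMDS, THF, −78 °C) would give the ylide (S)-(2-methylbutylidene)triphenylphosphorane F5, which with methyl 7-oxoheptanoate (COC(=O)CCCCCC=O) should give methyl (S,Z)-9-methylundec-7-enoate F6 by Wittig reaction. Hydrogenation over Pt/C (chosen to limit double-bond migration towards the allylic stereocentre) would give methyl (S)-9-methylundecanoate F7, and saponification (LiOH, THF/H2O, then HCl) would give 5.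

Step 3. The risk is competing O-alkylation of the 3-hydroxyl group and a sluggish SN2 reaction of the long-chain bromide under bicarbonate. The fallback protects the phenols before the ester is built, sets out from 7 and comes back at 10, replacing steps 3 and 4. Acid 7 would be perbenzylated (BnBr 3.5 equiv, K2CO3, DMF, 60 °C) to benzyl 2,3-bis(benzyloxy)benzoate F8. Saponification (NaOH, MeOH/THF/H2O, then HCl) would give 2,3-bis(benzyloxy)benzoic acid F9, whose caesium salt (Cs2CO3, DMF, 50 °C) would be alkylated with 8 to give 10.

Further compounds
F1 | step 7 | (S)-1-bromo-8-methyldecane | CC[C@H](C)CCCCCCCBr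
F2 | step 7 | (S)-8-methyldecylmagnesium bromide | CC[C@H](C)CCCCCCC[Mg]Br
F3 | step 7 | (S)-1-bromo-18-methylicosane | CC[C@H](C)CCCCCCCCCCCCCCCCCBr
F4 | step 1 | (S)-(2-methylbutyl)triphenylphosphonium bromide | CC[C@H](C)C[P+](c1ccccc1)(c1ccccc1)c1ccccc1.[Br-]
F5 | step 1 | (S)-(2-methylbutylidene)triphenylphosphorane | CC[C@H](C)C=P(c1ccccc1)(c1ccccc1)c1ccccc1
F6 | step 1 | methyl (S,Z)-9-methylundec-7-enoate | CC[C@H](C)/C=C\CCCCCC(=O)OC
F7 | step 1 | methyl (S)-9-methylundecanoate | CC[C@H](C)CCCCCCCC(=O)OC
F8 | step 3 | benzyl 2,3-bis(benzyloxy)benzoate | O=C(OCc1ccccc1)c1cccc(OCc2ccccc2)c1OCc1ccccc1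
F9 | step 3 | 2,3-bis(benzyloxy)benzoic acid | OC(=O)c1cccc(OCc2ccccc2)c1OCc1ccccc1
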